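## Retrosynthetic overview

1. Target ⇐ C2-symmetric macrocyclic diol (all four phenols as MOM ethers) by one benzylic O-methylation and MOM removal. This follows the presumed biosynthetic order: macrocycle first, O-tailoring last.
2. Macrocyclic diol ⇐ two molecules of one monomer by head-to-tail double C-alkylation. The resorcinol C2 carbon (as aryl–metal) displaces the secondary sulfonate of the partner with inversion, the chemical counterpart of the enzymatic Friedel–Crafts alkylation by a secondary alkyl chloride.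
3. Ring formation: intermolecular C–C bond first, then closure of the 22-membered [7.7]paracyclophane (the only ring made), both in one flask.
4. Monomer (aryl bromide, C1–OH, C3–Cl, C7–OTs) ⇐ anti-1,3-diol monoacetate (Cl by inversion) ⇐ aldol adduct (Evans–Tishchenko).
5. Aldol adduct ⇐ 4-bromo-3,5-bis(methoxymethoxy)benzaldehyde + (S)-δ-tosyloxy methyl ketone; ketone ⇐ (S)-1,2-epoxyhexane + butenyl Grignard.

Numbering used in names: C1 = benzylic oxygenated carbon, C3 = chlorinated carbon, C7 = carbon that becomes the butyl-bearing benzylic carbon, C8–C11 = butyl.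

Assumption: (+)-Ipc2BCl is taken to direct the methyl-ketone enol borinate to the Si face of the aldehyde (giving 1S); if the sense proves opposite, (−)-Ipc2BCl is used instead.

## Route

Step 1
Reactants: 1 4-bromo-3,5-dimethoxybenzaldehyde
Product: 2 4-bromo-3,5-dihydroxybenzaldehyde
Conditions: BBr3 (3 equiv), CH2Cl2, −78 °C → rt; H2O
Reagents that add atoms: none
Why: Lewis-acid ether cleavage (BBr3 demethylation) removes both aryl methyl ethers while the aldehyde is only complexed and returns on aqueous work-up; no stereocentre is involved.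

Step 2
Reactants: 2 4-bromo-3,5-dihydroxybenzaldehyde
Product: 3 4-bromo-3,5-bis(methoxymethoxy)benzaldehyde
Conditions: MOMCl (2.6 equiv), K2CO3 (3 equiv), DMF, 0 °C → rt
Reagents that add atoms: chloromethyl methyl ether (MOMCl), COCCl
Why: Williamson O-alkylation of the two acidic phenols gives MOM ethers, which survive organolithium and Grignard chemistry, chelate the later aryl–metal and come off under mild acid at the end.

Step 3
Reactants: 4 (S)-1,2-epoxyhexane; 5 but-3-en-1-ylmagnesium bromide
Product: 6 (S)-dec-1-en-6-ol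
Conditions: CuI (10 mol %), THF, −30 → 0 °C; aq NH4Cl
Reagents that add atoms: none
Why: copper-catalysed Grignard opening of a terminal epoxide occurs only at the CH2 terminus, so the stereocentre of 4 is carried over untouched as the future C7 carbinol (S).

Step 4
Reactants: 6 (S)-dec-1-en-6-ol
Product: 7 (S)-dec-1-en-6-yl 4-methylbenzenesulfonate
Conditions: TsCl (1.5 equiv), Et3N (2 equiv), Me3N·HCl (10 mol %), CH2Cl2, 0 °C
Reagents that add atoms: p-toluenesulfonyl chloride (TsCl), Cc1ccc(cc1)S(=O)(=O)Cl
Why: O-sulfonylation leaves the C–O bond intact (retention, S), and the tosylate serves both as the only protection of this oxygen and as the leaving group of the key step.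

Step 5
Reactants: 7 (S)-dec-1-en-6-yl 4-methylbenzenesulfonate
Product: 8 (S)-9-oxodecan-5-yl 4-methylbenzenesulfonate
Conditions: PdCl2 (10 mol %), CuCl (1 equiv), O2 (1 atm), DMF/H2O 7:1, rt
Reagents that add atoms: water, O
Why: Wacker–Tsuji oxidation of a terminal alkene is Markovnikov-selective for the methyl ketone and does not touch a secondary tosylate at room temperature.

Step 6
Reactants: 8 (S)-9-oxodecan-5-yl 4-methylbenzenesulfonate; 3 4-bromo-3,5-bis(methoxymethoxy)benzaldehyde
Product: 11 (1S,7S)-1-[4-bromo-3,5-bis(methoxymethoxy)phenyl]-1-hydroxy-3-oxoundecan-7-yl 4-methylbenzenesulfonate, via enol diisopinocampheylborinate 9 (not isolated), via boron aldolate 10 (not isolated)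
Conditions: (+)-Ipc2BCl (1.4 equiv), Et3N (1.8 equiv), Et2O, −78 → 0 °C; then 3, −78 → −20 °C, 16 h; then MeOH, pH 7 buffer, H2O2, 0 °C
Reagents that add atoms: none
Why: Paterson boron aldol reaction, in which Ipc2BCl/Et3N enolises the methyl side regioselectively and the chiral enol borinate adds to the Si face of the aldehyde through a cyclic transition state to set C1 as S (about 80–90 % ee expected; the minor C1 series is diastereomeric because C7 is fixed and is purged at the macrocycle).

Step 7
Reactants: 11 (1S,7S)-1-[4-bromo-3,5-bis(methoxymethoxy)phenyl]-1-hydroxy-3-oxoundecan-7-yl 4-methylbenzenesulfonate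
Product: 12 (1S,3R,7S)-1-acetoxy-1-[4-bromo-3,5-bis(methoxymethoxy)phenyl]-3-hydroxyundecan-7-yl 4-methylbenzenesulfonate
Conditions: CH3CHO (8 equiv), SmI2 (30 mol %), THF, −10 °C; crude product used at once
Reagents that add atoms: acetaldehyde, CC=O
Why: Evans–Tishchenko reduction, in which the samarium-bound hemiacetal of the C1 hydroxyl delivers hydride intramolecularly to the C3 ketone through a chair transition state, giving the 1,3-anti alcohol (3R) and leaving C1 protected as its acetate in the same operation.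

Step 8
Reactants: 12 (1S,3R,7S)-1-acetoxy-1-[4-bromo-3,5-bis(methoxymethoxy)phenyl]-3-hydroxyundecan-7-yl 4-methylbenzenesulfonate
Product: 13 (1S,3S,7S)-1-acetoxy-1-[4-bromo-3,5-bis(methoxymethoxy)phenyl]-3-chloroundecan-7-yl 4-methylbenzenesulfonate
Conditions: PPh3 (2 equiv), NCS (2 equiv), THF, 0 °C → rt (phosphonium salt pre-formed before 12 is added)
Reagents that add atoms: N-chlorosuccinimide, O=C1CCC(=O)N1Cl
Why: Appel-type chlorination, in which chloride displaces the alkoxyphosphonium ion by SN2 with inversion (3R alcohol → 3S chloride, now syn to the C1 oxygen), under neutral conditions that spare the C7 tosylate.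

Step 9
Reactants: 13 (1S,3S,7S)-1-acetoxy-1-[4-bromo-3,5-bis(methoxymethoxy)phenyl]-3-chloroundecan-7-yl 4-methylbenzenesulfonate
Product: 14 (1S,3S,7S)-1-[4-bromo-3,5-bis(methoxymethoxy)phenyl]-3-chloro-1-hydroxyundecan-7-yl 4-methylbenzenesulfonate
Conditions: K2CO3 (0.3 equiv), MeOH, 0 °C
Reagents that add atoms: none
Why: base-catalysed transesterification removes the acetate at 0 °C, far below the temperatures needed for oxetane closure onto the C3 chloride or methanolysis of the secondary tosylate, and no stereocentre is touched.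

Step 10
Reactants: 14 (1S,3S,7S)-1-[4-bromo-3,5-bis(methoxymethoxy)phenyl]-3-chloro-1-hydroxyundecan-7-yl 4-methylbenzenesulfonate (two molecules)
Product: 18 C2-symmetric macrocyclic diol (tetra-MOM ether of the [7.7]paracyclophane core; both C1 carbinols S; both C3 chlorides S; both butyl-bearing C7 carbons R), via aryllithium alkoxide 15 (not isolated), via arylmagnesium bromide 16 (not isolated), via linear dimer 17 (not isolated)
Conditions: t-BuLi (3.05 equiv), THF, −78 °C, 10 min; MgBr2·OEt2 (1.05 equiv), −78 → −20 °C; dilute to 0.01–0.02 M; CuI (20 mol %), TMEDA (40 mol %), LiOMe (1 equiv), 0 °C, 36 h; aq NH4Cl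
Reagents that add atoms: none
Why: Proposed new method: Parham-type Br/Li exchange (much faster at −78 °C than attack on the sulfonate) gives the C2 aryl anion chelated by both MOM oxygens, and after Mg transmetalation the CuI/TMEDA/LiOMe-derived aryl cuprate displaces the secondary C7 tosylate of a second molecule by SN2 at carbon and reductive elimination, after which the linear dimer closes the 22-membered ring in the same way, so both C7 centres invert from S to R; the monomer cannot cyclise on itself (it would be a [7]paracyclophane), the C3 chlorides are inert to copper-catalysed substitution, and the closest known reactions are the displacement of unactivated secondary tosylates by lithium diarylcuprates and by Grignard reagents under CuI/TMEDA/LiOMe catalysis, both with clean inversion.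

Step 11
Reactants: 18 C2-symmetric macrocyclic diol
Product: 19 macrocyclic mono-methyl ether (one C1 carbinol as methyl ether; the other free; four MOM ethers)
Conditions: Me3OBF4 (0.6 equiv), 1,8-bis(dimethylamino)naphthalene (1.0 equiv), CH2Cl2, 0 °C → rt; recovered 18 recycled
Reagents that add atoms: trimethyloxonium tetrafluoroborate, C[O+](C)C.F[B-](F)(F)F
Why: Meerwein-salt O-methylation under non-basic conditions (no alkoxide, so no oxetane formation or HCl loss) methylates with retention, and because the two carbinols of 18 are related by the C2 axis, mono-methylation gives one compound, formed statistically (about 40–45 % per pass).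

Step 12
Reactants: 19 macrocyclic mono-methyl ether
Product: 20 target
Conditions: HCl (1.25 M in MeOH), THF, rt, 2–3 h; NaHCO3 quench
Reagents that add atoms: none
Why: acid-catalysed acetal exchange removes the four aryl MOM ethers well before the benzylic C–O bonds can ionise (each benzylic cation is destabilised by two meta oxygens), and the secondary chlorides and all six stereocentres are untouched.

## Compound list

1 | 4-bromo-3,5-dimethoxybenzaldehyde | COc1cc(C=O)cc(OC)c1Br | starting material
2 | 4-bromo-3,5-dihydroxybenzaldehyde | Oc1cc(C=O)cc(O)c1Br | intermediate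
3 | 4-bromo-3,5-bis(methoxymethoxy)benzaldehyde | COCOc1cc(C=O)cc(OCOC)c1Br | intermediate
4 | (S)-1,2-epoxyhexane | CCCC[C@H]1CO1 | starting material
5 | but-3-en-1-ylmagnesium bromide (commercial THF solution) | C=CCC[Mg]Br | starting material
6 | (S)-dec-1-en-6-ol | CCCC[C@H](O)CCCC=C | intermediate
7 | (S)-dec-1-en-6-yl 4-methylbenzenesulfonate | CCCC[C@H](OS(=O)(=O)c1ccc(C)cc1)CCCC=C | intermediate
8 | (S)-9-oxodecan-5-yl 4-methylbenzenesulfonate | CCCC[C@H](OS(=O)(=O)c1ccc(C)cc1)CCCC(C)=O | intermediate
9 | enol diisopinocampheylborinate of 8 (boron on the enol oxygen of the methyl side) | CCCC[C@H](OS(=O)(=O)c1ccc(C)cc1)CCCC(=C)OB([C@H]1C[C@H]2C[C@@H]([C@@H]1C)C2(C)C)[C@H]1C[C@H]2C[C@@H]([C@@H]1C)C2(C)C | intermediate (not isolated)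
10 | boron aldolate (O-diisopinocampheylboryl derivative of 11) | CCCC[C@H](OS(=O)(=O)c1ccc(C)cc1)CCCC(=O)C[C@H](OB([C@H]1C[C@H]2C[C@@H]([C@@H]1C)C2(C)C)[C@H]1C[C@H]2C[C@@H]([C@@H]1C)C2(C)C)c1cc(OCOC)c(Br)c(OCOC)c1 | intermediate (not isolated)
11 | (1S,7S)-1-[4-bromo-3,5-bis(methoxymethoxy)phenyl]-1-hydroxy-3-oxoundecan-7-yl 4-methylbenzenesulfonate | CCCC[C@H](OS(=O)(=O)c1ccc(C)cc1)CCCC(=O)C[C@H](O)c1cc(OCOC)c(Br)c(OCOC)c1 | intermediate
12 | (1S,3R,7S)-1-acetoxy-1-[4-bromo-3,5-bis(methoxymethoxy)phenyl]-3-hydroxyundecan-7-yl 4-methylbenzenesulfonate | CCCC[C@H](OS(=O)(=O)c1ccc(C)cc1)CCC[C@@H](O)C[C@H](OC(C)=O)c1cc(OCOC)c(Br)c(OCOC)c1 | intermediate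
13 | (1S,3S,7S)-1-acetoxy-1-[4-bromo-3,5-bis(methoxymethoxy)phenyl]-3-chloroundecan-7-yl 4-methylbenzenesulfonate | CCCC[C@H](OS(=O)(=O)c1ccc(C)cc1)CCC[C@H](Cl)C[C@H](OC(C)=O)c1cc(OCOC)c(Br)c(OCOC)c1 | intermediate
14 | (1S,3S,7S)-1-[4-bromo-3,5-bis(methoxymethoxy)phenyl]-3-chloro-1-hydroxyundecan-7-yl 4-methylbenzenesulfonate (monomer) | CCCC[C@H](OS(=O)(=O)c1ccc(C)cc1)CCC[C@H](Cl)C[C@H](O)c1cc(OCOC)c(Br)c(OCOC)c1 | intermediate
15 | aryllithium lithium alkoxide of 14 (Li in place of Br; C1–OLi) | CCCC[C@H](OS(=O)(=O)c1ccc(C)cc1)CCC[C@H](Cl)C[C@H](O[Li])c1cc(OCOC)c([Li])c(OCOC)c1 | intermediate (not isolated)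
16 | arylmagnesium bromide of 14 (MgBr in place of Br; C1–OLi) | CCCC[C@H](OS(=O)(=O)c1ccc(C)cc1)CCC[C@H](Cl)C[C@H](O[Li])c1cc(OCOC)c([Mg]Br)c(OCOC)c1 | intermediate (not isolated)
17 | linear head-to-tail dimer (one aryl–C7 bond formed, that C7 now R; one aryl–MgBr and one C7–OTs remaining) | CCCC[C@H](OS(=O)(=O)c1ccc(C)cc1)CCC[C@H](Cl)C[C@H](O[Li])c1cc(OCOC)c(c(OCOC)c1)[C@H](CCCC)CCC[C@H](Cl)C[C@H](O[Li])c1cc(OCOC)c([Mg]Br)c(OCOC)c1 | intermediate (not isolated)
18 | C2-symmetric macrocyclic diol: 22-membered [7.7]paracyclophane, four phenols as MOM ethers, both benzylic carbinols free (S), both chlorides (S), both butyl-bearing benzylic carbons (R) | CCCC[C@@H]1CCC[C@H](Cl)C[C@H](O)c2cc(OCOC)c(c(OCOC)c2)[C@H](CCCC)CCC[C@H](Cl)C[C@H](O)c2cc(OCOC)c1c(OCOC)c2 | intermediate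
19 | macrocyclic mono-methyl ether: as 18 with one benzylic carbinol as its methyl ether | CCCC[C@@H]1CCC[C@H](Cl)C[C@H](OC)c2cc(OCOC)c(c(OCOC)c2)[C@H](CCCC)CCC[C@H](Cl)C[C@H](O)c2cc(OCOC)c1c(OCOC)c2 | intermediate
20 | target | CCCC[C@@H]1CCC[C@H](Cl)C[C@H](OC)c2cc(O)c(c(O)c2)[C@H](CCCC)CCC[C@H](Cl)C[C@H](O)c2cc(O)c1c(O)c2 | target

## Step count and risks

Total steps: 12. Longest linear sequence: 10 steps (from 4: steps 3–12).

Steps most likely to fail:

Step 10 (one-flask cyclodimerisation). The doubly ortho-substituted aryl nucleophile must displace an unactivated secondary tosylate twice; elimination, protonation, oligomers and bromide exchange at C7 compete. Realistic yield is 15–25 %. Fallback: form the aryl–C7 bond first on simple fragments, where the Grignard can be used in excess, and close the ring by a head-to-tail double aldol. It sets out from 3 and 7. Aldehyde 3 is masked in the flask as its lithium α-amino alkoxide (LiN(Me)CH2CH2NMe2), exchanged with t-BuLi, transmetalated with MgBr2·OEt2 and coupled with 7 (CuI/TMEDA/LiOMe, inversion) to give 4-[(5R)-dec-9-en-5-yl]-3,5-bis(methoxymethoxy)benzaldehyde F1. Wacker oxidation gives 4-[(5R)-9-oxodecan-5-yl]-3,5-bis(methoxymethoxy)benzaldehyde F2. Slow addition of F2 to (+)-Ipc2BCl/Et3N at high dilution gives the macrocyclic bis(β-hydroxy ketone) F3. Double Evans–Tishchenko reduction (CH3CHO, SmI2) gives the macrocyclic bis-acetate diol F4, double Appel chlorination gives the macrocyclic bis-acetate dichloride F5, and K2CO3/MeOH brings the sequence back to the route at 18.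

Step 6 (aldol enantioselectivity). Methyl-ketone boron aldols often give only 70–90 % ee, and the boron chloride may attack a MOM ether. Fallback: set C1 by catalytic asymmetric conjugate borylation instead of an aldol. It sets out from 3 and 8. Claisen–Schmidt condensation (Ba(OH)2·8H2O, EtOH, 0 °C) gives the E-enone F6. Copper-catalysed β-borylation (CuCl, NaOt-Bu, Josiphos antipode chosen for the S boronate, B2pin2, MeOH, THF) gives the β-boryl ketone F7. Oxidation with NaBO3 (retention) returns to the route at 11.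

Step 11 (mono-methylation). It is statistical, and over-methylation gives the dimethyl ether. Fallback: differentiate before ring formation. It sets out from 14. Full methylation of part of 14 (Me3OBF4, proton sponge) gives the methyl ether monomer F8. Co-cyclodimerisation of F8 with 14 (1:1) under the step 10 conditions gives 19 directly, alongside 18 and the dimethyl ether, and returns to the route at 19.

## Further compounds

F1 | step 10 | 4-[(5R)-dec-9-en-5-yl]-3,5-bis(methoxymethoxy)benzaldehyde | CCCC[C@H](CCCC=C)c1c(OCOC)cc(C=O)cc1OCOC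
F2 | step 10 | 4-[(5R)-9-oxodecan-5-yl]-3,5-bis(methoxymethoxy)benzaldehyde | CCCC[C@H](CCCC(C)=O)c1c(OCOC)cc(C=O)cc1OCOC
F3 | step 10 | macrocyclic bis(β-hydroxy ketone) (C1 carbinols S; C3 ketones; C7 carbons R; four MOM ethers) | CCCC[C@@H]1CCCC(=O)C[C@H](O)c2cc(OCOC)c(c(OCOC)c2)[C@H](CCCC)CCCC(=O)C[C@H](O)c2cc(OCOC)c1c(OCOC)c2
F4 | step 10 | macrocyclic bis-acetate diol (C1 acetates S; C3 alcohols R; C7 carbons R) | CCCC[C@@H]1CCC[C@@H](O)C[C@H](OC(C)=O)c2cc(OCOC)c(c(OCOC)c2)[C@H](CCCC)CCC[C@@H](O)C[C@H](OC(C)=O)c2cc(OCOC)c1c(OCOC)c2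
F5 | step 10 | macrocyclic bis-acetate dichloride (C1 acetates S; C3 chlorides S; C7 carbons R) | CCCC[C@@H]1CCC[C@H](Cl)C[C@H](OC(C)=O)c2cc(OCOC)c(c(OCOC)c2)[C@H](CCCC)CCC[C@H](Cl)C[C@H](OC(C)=O)c2cc(OCOC)c1c(OCOC)c2
F6 | step 6 | (S,E)-11-[4-bromo-3,5-bis(methoxymethoxy)phenyl]-9-oxoundec-10-en-5-yl 4-methylbenzenesulfonate | CCCC[C@H](OS(=O)(=O)c1ccc(C)cc1)CCCC(=O)/C=C/c1cc(OCOC)c(Br)c(OCOC)c1
F7 | step 6 | (1S,7S)-1-[4-bromo-3,5-bis(methoxymethoxy)phenyl]-3-oxo-1-(pinacolboryl)undecan-7-yl 4-methylbenzenesulfonate | CCCC[C@H](OS(=O)(=O)c1ccc(C)cc1)CCCC(=O)C[C@H](B1OC(C)(C)C(C)(C)O1)c1cc(OCOC)c(Br)c(OCOC)c1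
F8 | step 11 | (1S,3S,7S)-1-[4-bromo-3,5-bis(methoxymethoxy)phenyl]-3-chloro-1-methoxyundecan-7-yl 4-methylbenzenesulfonate | CCCC[C@H](OS(=O)(=O)c1ccc(C)cc1)CCC[C@H](Cl)C[C@H](OC)c1cc(OCOC)c(Br)c(OCOC)c1
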